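**Retrosynthetic overview**
1. Target ⇒ Lindlar semihydrogenation of the C7 arylpropiolate; C11 CH2OH ⇒ Stille hydroxymethylation of a C4 enol triflate.
2. C7 ester with free 8-OH and 10-OH ⇒ Ti-mediated C7 opening of a 7α,8α-epoxy-10-ol by 3-(4-hydroxyphenyl)propiolic acid (from 4-iodophenol and propiolic acid).
3. Epoxy alcohol ⇒ Sharpless epoxidation of the C7=C8 allylic alcohol ⇒ keto enoate (enol triflation, then tert-butyl ester to CH2OH).
4. Cyclopentene ring (formed second) ⇒ phosphine-catalysed [3+2] annulation of tert-butyl allenoate onto the enone of a 6-acyloxy-2H-pyran-3(6H)-one.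
5. Pyranone ring (formed first) ⇒ Achmatowicz ring expansion of furfuryl alcohol, then dynamic kinetic esterification of the lactol with (R)-3-methylpentanoic acid, which sets C1 and through it C5 and C9.

Assumption: (R)-3-methylpentanoic acid and tert-butyl buta-2,3-dienoate are bought (the tert-butyl group is a protecting group on six-heavy-atom buta-2,3-dienoic acid); α/β and C-numbers use iridoid numbering (C1 acetal, O2, C3=C4, C5, C6, C7, C8, C9, C10 on C8, C11 on C4; H-5 and H-9 are β).

**Step 1**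
Reactants: 1 furfuryl alcohol
Product: 2 6-hydroxy-2H-pyran-3(6H)-one
Conditions: NBS (1.05 equiv), NaHCO3, NaOAc, THF–H2O (4:1), 0 °C
Reagents that add atoms: water, O
Why: Achmatowicz rearrangement, in which oxidation of the furan at C5, hydrolytic opening to the cis-enedione and re-closure of the primary alcohol onto the aldehyde expand the furan to the six-membered pyranone lactol (racemic and configurationally labile, so no stereocentre is fixed yet).

**Step 2**
Reactants: 2 6-hydroxy-2H-pyran-3(6H)-one; 3 (3R)-3-methylpentanoic acid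
Product: 5 (2S)-5-oxo-5,6-dihydro-2H-pyran-2-yl (3R)-3-methylpentanoate, via mixed pivalic anhydride 4 (not isolated)
Conditions: Piv2O (1.3 equiv), i-Pr2NEt (2 equiv), (S)-benzotetramisole (5 mol %), toluene, 0 °C
Reagents that add atoms: none
Why: Proposed new method: dynamic kinetic asymmetric esterification of a racemising lactol with a free carboxylic acid, in which Piv2O converts the acid into mixed anhydride 4, the isothiourea attacks its unhindered acyl group to give a chiral N-acyl isothiouronium, and this acylates one enantiomer of the lactol while base-promoted ring–chain tautomerism keeps racemising the rest, so all of 2 is funnelled to the (S)-acetal ester; the closest known chemistry is isothiourea-catalysed DYKAT acylation of this lactol with symmetric anhydrides combined with mixed-anhydride (Piv2O) kinetic resolution of secondary alcohols with free acids, and the catalyst antipode is used if the first run shows the opposite sense at C1.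

**Step 3**
Reactants: 5 (2S)-5-oxo-5,6-dihydro-2H-pyran-2-yl (3R)-3-methylpentanoate; 6 tert-butyl buta-2,3-dienoate
Product: 7 tert-butyl (1S,4aS,7aS)-1-{[(3R)-3-methylpentanoyl]oxy}-4-oxo-1,3,4,4a,5,7a-hexahydrocyclopenta[c]pyran-7-carboxylate
Conditions: PPh3 (10 mol %), toluene, rt to 60 °C
Reagents that add atoms: none
Why: Lu phosphine-catalysed [3+2] annulation, in which the phosphonium dienolate of the allenoate adds through its α-carbon to the enone β-carbon (C9) and closes at C5 on the face anti to the C1 acyloxy group, giving the cis-fused cyclopentene with H-5 and H-9 cis to the acyloxy group (C5 and C9 set from C1).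

**Step 4**
Reactants: 7 tert-butyl (1S,4aS,7aS)-1-{[(3R)-3-methylpentanoyl]oxy}-4-oxo-1,3,4,4a,5,7a-hexahydrocyclopenta[c]pyran-7-carboxylate
Product: 8 tert-butyl (1S,4aS,7aS)-1-{[(3R)-3-methylpentanoyl]oxy}-4-{[(trifluoromethyl)sulfonyl]oxy}-1,4a,5,7a-tetrahydrocyclopenta[c]pyran-7-carboxylate
Conditions: KHMDS (1.05 equiv), THF, −78 °C; PhNTf2, −78 to −20 °C
Reagents that add atoms: N-phenyl-bis(trifluoromethanesulfonimide), O=S(=O)(N(c1ccccc1)S(=O)(=O)C(F)(F)F)C(F)(F)F
Why: Kinetic enolate O-triflation, in which the bulky amide removes a proton from the unhindered, oxygen-acidified C3 methylene and not the tertiary ring-fusion C5–H, giving the C3=C4 enol triflate that holds the place of C11 and deactivates this double bond for the following steps.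

**Step 5**
Reactants: 8 tert-butyl (1S,4aS,7aS)-1-{[(3R)-3-methylpentanoyl]oxy}-4-{[(trifluoromethyl)sulfonyl]oxy}-1,4a,5,7a-tetrahydrocyclopenta[c]pyran-7-carboxylate
Product: 10 (1S,4aS,7aS)-7-(hydroxymethyl)-4-{[(trifluoromethyl)sulfonyl]oxy}-1,4a,5,7a-tetrahydrocyclopenta[c]pyran-1-yl (3R)-3-methylpentanoate, via free carboxylic acid 9 (not isolated)
Conditions: TFA, CH2Cl2, 0 °C; evaporate (toluene azeotrope); then BH3·THF (1.1 equiv), THF, −10 to 0 °C
Reagents that add atoms: none
Why: Acidolysis of the tert-butyl ester (loss of isobutene) followed by chemoselective borane reduction of the carboxylic acid, which is reduced through its acyloxyborane far faster than the C1 ester or the vinyl triflate, gives the C10 allylic alcohol without any hydride strong enough to touch the acyl acetal.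

**Step 6**
Reactants: 10 (1S,4aS,7aS)-7-(hydroxymethyl)-4-{[(trifluoromethyl)sulfonyl]oxy}-1,4a,5,7a-tetrahydrocyclopenta[c]pyran-1-yl (3R)-3-methylpentanoate
Product: 11 7α,8α-epoxide of 10 (7R,8R; oxirane oxygen cis to C1 and trans to H-9; CH2OH on C8 β)
Conditions: Ti(Oi-Pr)4 (1.0 equiv), D-(−)-DIPT (1.2 equiv), t-BuOOH (2 equiv, decane), 4 Å MS, CH2Cl2, −20 °C
Reagents that add atoms: tert-butyl hydroperoxide, CC(C)(C)OO
Why: Sharpless asymmetric epoxidation, in which the D-(−)-tartrate–titanium complex delivers oxygen to the α (concave) face of this 2,3-(E)-disubstituted allylic alcohol under reagent control (mismatched with the convex-face bias, so a separable minor β-epoxide is expected), setting C7 and C8 while the electron-poor enol triflate is untouched.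

**Step 7**
Reactants: 12 4-iodophenol; 13 propiolic acid
Product: 14 3-(4-hydroxyphenyl)prop-2-ynoic acid
Conditions: Pd(PPh3)4 (3 mol %), DBU (2.2 equiv), DMSO, 35 °C; aq. HCl work-up
Reagents that add atoms: none
Why: Copper-free Sonogashira-type coupling of the aryl iodide with the propiolate anion, run near room temperature so that the arylpropiolic acid does not decarboxylate and with the alkyne as its carboxylate so that phenoxide conjugate addition is suppressed.

**Step 8**
Reactants: 11 7α,8α-epoxide of 10; 14 3-(4-hydroxyphenyl)prop-2-ynoic acid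
Product: 15 (1S,4aS,6S,7R,7aS)-7-hydroxy-7-(hydroxymethyl)-6-{[3-(4-hydroxyphenyl)prop-2-ynoyl]oxy}-4-{[(trifluoromethyl)sulfonyl]oxy}-1,4a,5,6,7,7a-hexahydrocyclopenta[c]pyran-1-yl (3R)-3-methylpentanoate
Conditions: Ti(Oi-Pr)4 (2.5 equiv), 14 (1.5 equiv), CH2Cl2, rt
Reagents that add atoms: none
Why: Titanium-mediated regioselective opening of a 2,3-epoxy alcohol by a carboxylic acid, in which the carboxylate bound to the titanium epoxy-alkoxide attacks C7 (C-3 of the epoxy alcohol, secondary, from the open β face) with inversion, giving the 7β-ester and freeing the 8α-OH and 10-OH in their final configuration.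

**Step 9**
Reactants: 15 (1S,4aS,6S,7R,7aS)-7-hydroxy-7-(hydroxymethyl)-6-{[3-(4-hydroxyphenyl)prop-2-ynoyl]oxy}-4-{[(trifluoromethyl)sulfonyl]oxy}-1,4a,5,6,7,7a-hexahydrocyclopenta[c]pyran-1-yl (3R)-3-methylpentanoate
Product: 16 (1S,4aS,6S,7R,7aS)-7-hydroxy-4,7-bis(hydroxymethyl)-6-{[3-(4-hydroxyphenyl)prop-2-ynoyl]oxy}-1,4a,5,6,7,7a-hexahydrocyclopenta[c]pyran-1-yl (3R)-3-methylpentanoate
Conditions: Bu3SnCH2OH (1.5 equiv), Pd2(dba)3 (2.5 mol %), AsPh3 (20 mol %), LiCl (3 equiv), NMP, 50 °C
Reagents that add atoms: (tributylstannyl)methanol, CCCC[Sn](CCCC)(CCCC)CO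
Why: Stille coupling of the enol triflate with the hydroxymethylstannane puts CH2OH on C4 with the C3=C4 bond in place, under neutral conditions that the free hydroxyls, the alkynoate and the acyl acetal tolerate.

**Step 10**
Reactants: 16 (1S,4aS,6S,7R,7aS)-7-hydroxy-4,7-bis(hydroxymethyl)-6-{[3-(4-hydroxyphenyl)prop-2-ynoyl]oxy}-1,4a,5,6,7,7a-hexahydrocyclopenta[c]pyran-1-yl (3R)-3-methylpentanoate
Product: 17 (1S,4aS,6S,7R,7aS)-7-hydroxy-4,7-bis(hydroxymethyl)-6-{[(2Z)-3-(4-hydroxyphenyl)prop-2-enoyl]oxy}-1,4a,5,6,7,7a-hexahydrocyclopenta[c]pyran-1-yl (3R)-3-methylpentanoate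
Conditions: H2 (1 atm), Lindlar catalyst, quinoline, EtOAc, rt
Reagents that add atoms: none
Why: Lindlar semihydrogenation adds H2 syn to the alkynoate to give the (Z)-p-coumarate as the last step, so the Z-alkene never meets Pd/heat or base, and the poisoned catalyst leaves the trisubstituted enol ether and both esters alone.

**Compound list**
1 | furfuryl alcohol (furan-2-ylmethanol) | OCc1ccco1 | starting material
2 | 6-hydroxy-2H-pyran-3(6H)-one (racemic lactol) | OC1OCC(=O)C=C1 | intermediate
3 | (3R)-3-methylpentanoic acid | CC[C@@H](C)CC(=O)O | starting material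
4 | (3R)-3-methylpentanoic pivalic anhydride | CC[C@@H](C)CC(=O)OC(=O)C(C)(C)C | intermediate
5 | (2S)-5-oxo-5,6-dihydro-2H-pyran-2-yl (3R)-3-methylpentanoate | CC[C@@H](C)CC(=O)O[C@H]1C=CC(=O)CO1 | intermediate
6 | tert-butyl buta-2,3-dienoate | C=C=CC(=O)OC(C)(C)C | starting material
7 | tert-butyl (1S,4aS,7aS)-1-{[(3R)-3-methylpentanoyl]oxy}-4-oxo-1,3,4,4a,5,7a-hexahydrocyclopenta[c]pyran-7-carboxylate | CC[C@@H](C)CC(=O)O[C@@H]1OCC(=O)[C@H]2CC=C(C(=O)OC(C)(C)C)[C@@H]12 | intermediate
8 | tert-butyl (1S,4aS,7aS)-1-{[(3R)-3-methylpentanoyl]oxy}-4-{[(trifluoromethyl)sulfonyl]oxy}-1,4a,5,7a-tetrahydrocyclopenta[c]pyran-7-carboxylate | CC[C@@H](C)CC(=O)O[C@@H]1OC=C(OS(=O)(=O)C(F)(F)F)[C@H]2CC=C(C(=O)OC(C)(C)C)[C@@H]12 | intermediate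
9 | (1S,4aS,7aS)-1-{[(3R)-3-methylpentanoyl]oxy}-4-{[(trifluoromethyl)sulfonyl]oxy}-1,4a,5,7a-tetrahydrocyclopenta[c]pyran-7-carboxylic acid | CC[C@@H](C)CC(=O)O[C@@H]1OC=C(OS(=O)(=O)C(F)(F)F)[C@H]2CC=C(C(=O)O)[C@@H]12 | intermediate
10 | (1S,4aS,7aS)-7-(hydroxymethyl)-4-{[(trifluoromethyl)sulfonyl]oxy}-1,4a,5,7a-tetrahydrocyclopenta[c]pyran-1-yl (3R)-3-methylpentanoate | CC[C@@H](C)CC(=O)O[C@@H]1OC=C(OS(=O)(=O)C(F)(F)F)[C@H]2CC=C(CO)[C@@H]12 | intermediate
11 | 7α,8α-epoxide of 10 (7R,8R; oxirane oxygen cis to C1, trans to H-9; CH2OH on C8 β; 1β-acyloxy, 4-triflyloxy, Δ3) | CC[C@@H](C)CC(=O)O[C@@H]1OC=C(OS(=O)(=O)C(F)(F)F)[C@H]2C[C@H]3O[C@@]3(CO)[C@@H]12 | intermediate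
12 | 4-iodophenol | Oc1ccc(I)cc1 | starting material
13 | propiolic acid (prop-2-ynoic acid) | C#CC(=O)O | starting material
14 | 3-(4-hydroxyphenyl)prop-2-ynoic acid | OC(=O)C#Cc1ccc(O)cc1 | intermediate
15 | (1S,4aS,6S,7R,7aS)-7-hydroxy-7-(hydroxymethyl)-6-{[3-(4-hydroxyphenyl)prop-2-ynoyl]oxy}-4-{[(trifluoromethyl)sulfonyl]oxy}-1,4a,5,6,7,7a-hexahydrocyclopenta[c]pyran-1-yl (3R)-3-methylpentanoate | CC[C@@H](C)CC(=O)O[C@@H]1OC=C(OS(=O)(=O)C(F)(F)F)[C@H]2C[C@H](OC(=O)C#Cc3ccc(O)cc3)[C@](O)(CO)[C@@H]12 | intermediate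
16 | (1S,4aS,6S,7R,7aS)-7-hydroxy-4,7-bis(hydroxymethyl)-6-{[3-(4-hydroxyphenyl)prop-2-ynoyl]oxy}-1,4a,5,6,7,7a-hexahydrocyclopenta[c]pyran-1-yl (3R)-3-methylpentanoate | CC[C@@H](C)CC(=O)O[C@@H]1OC=C(CO)[C@H]2C[C@H](OC(=O)C#Cc3ccc(O)cc3)[C@](O)(CO)[C@@H]12 | intermediate
17 | CNP0217341.1: (1S,4aS,6S,7R,7aS)-7-hydroxy-4,7-bis(hydroxymethyl)-6-{[(2Z)-3-(4-hydroxyphenyl)prop-2-enoyl]oxy}-1,4a,5,6,7,7a-hexahydrocyclopenta[c]pyran-1-yl (3R)-3-methylpentanoate | CC[C@@H](C)CC(=O)O[C@@H]1OC=C(CO)[C@H]2C[C@H](OC(=O)/C=C\c3ccc(O)cc3)[C@](O)(CO)[C@@H]12 | target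

**Step count and risks**
Total steps: 10. Longest linear sequence: 9 (steps 1–6 and 8–10); step 7 is a one-step side branch.

The three steps most likely to fail are steps 6, 2 and 4.

Step 6 is the weakest point, because the epoxide must form on the concave α face against the substrate's own bias and the α:β ratio may be low. The fallback sets out from 10 and comes back at 11. NBS in THF–H2O at 0 °C forms the bromonium ion on the convex β face, and water opens it at the tertiary C8 from the α face to give the bromohydrin (7β-bromo-8α,10-diol) F2. K2CO3 in acetone then closes the 8α-alkoxide onto C7 with inversion, giving the same α-epoxide 11 by substrate-controlled anti addition instead of reagent-controlled oxygen transfer. The risk there is competing attack of NBS on the enol triflate double bond, which is why it is not the first choice.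

Step 2 is the proposed new reaction. The doubts are competing pivaloylation, a lower selectivity with this acyl group, and the unverified sense of induction. The fallback uses known chemistry, sets out from 3 (with 2) and comes back at 5. Acid 3 is dehydrated with DCC (0.5 equiv, CH2Cl2) to its symmetric anhydride, (3R)-3-methylpentanoic anhydride F1. Lactol 2 is then acylated with F1 under the established isothiourea-catalysed DYKAT conditions for this lactol (chiral isothiourea, i-Pr2NEt, toluene, 0 °C), at the cost of one extra step and half of the acid.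

Step 4 depends on enolisation towards C3 and not towards the ring-fusion C5. The fallback sets out from 7 and comes back at 8. Thermodynamic silylation (TMSCl, NaI, Et3N, MeCN) gives the C3=C4 trimethylsilyl enol ether F3, whose double bond is conjugated with the ring oxygen. CsF and PhNTf2 in DME then convert F3 into enol triflate 8 without any strong base.

**Further compounds**
F1 | step 2 | (3R)-3-methylpentanoic anhydride | CC[C@@H](C)CC(=O)OC(=O)C[C@H](C)CC
F2 | step 6 | (1S,4aS,6S,7R,7aS)-6-bromo-7-hydroxy-7-(hydroxymethyl)-4-{[(trifluoromethyl)sulfonyl]oxy}-1,4a,5,6,7,7a-hexahydrocyclopenta[c]pyran-1-yl (3R)-3-methylpentanoate | CC[C@@H](C)CC(=O)O[C@@H]1OC=C(OS(=O)(=O)C(F)(F)F)[C@H]2C[C@H](Br)[C@](O)(CO)[C@@H]12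
F3 | step 4 | tert-butyl (1S,4aS,7aS)-1-{[(3R)-3-methylpentanoyl]oxy}-4-[(trimethylsilyl)oxy]-1,4a,5,7a-tetrahydrocyclopenta[c]pyran-7-carboxylate | CC[C@@H](C)CC(=O)O[C@@H]1OC=C(O[Si](C)(C)C)[C@H]2CC=C(C(=O)OC(C)(C)C)[C@@H]12
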